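In a one-step world, where Q + D gives QD and nothing else, every Q consumed stands as QD and the share is 100 per cent; this flask has a fork and a second bite.

| flask | Q | D | time | remark |
|---|---|---|---|---|
| larch | 0.10 M (fed, over 1.50 h) | 0.110 M | 1.5 h | all but Q at the start; Q goes in evenly over 1.50 h, the run ends at 1.5 h |
| alder | 0.10 M | 0.110 M | 1.5 h | everything together in a closed stirred flask, run for 1.5 h |
| elm | 0.10 M | 0.110 M |  | one stirred flow tank at steady state, fed with the mixture as stated, mean residence time 1.5 h |
| cedar | 0.10 M | 0.110 M (fed, over 1.50 h) | 1.5 h | a stirred flask in which D is dosed at a steady rate over 1.50 h without added volume, worked up at 1.5 h |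

    Q + D → QD (k1 = 6.15 M⁻¹ min⁻¹)
    Q + D → Z (k2 = 0.412 M⁻¹ min⁻¹)
    D → X (k3 = 2.13 × 10⁻⁵ min⁻¹)
    2 D → J (k4 = 0.0830 M⁻¹ min⁻¹)
    D + QD → DQD (k5 = 0.238 M⁻¹ min⁻¹)

- two of one species on the left: rate k times its square, two consumed each time
- the stated concentrations are those of everything mixed, before any reaction; amounts are the same in each set-up
- the feed brings no volume worth counting
- run time (larch): 1.5 h

* the set-up with the highest share of QD in all that became QD or Z or DQD, at the outlet or at the end ("none" if the first two lie within 2 percentage points) (larch / alder / elm / cedar / none)
* share of QD in all that became QD or Z or DQD, at the outlet or at the end, larch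
* share of QD in all that became QD or Z or DQD, at the outlet or at the end, alder
* share of QD in all that became QD or Z or DQD, at the outlet or at the end, elm
* share of QD in all that became QD or Z or DQD, at the outlet or at the end, cedar

Steps 1 and 2 use the same Q and D, so their rates keep one ratio at every moment, and I freeze it. The fork share, the part of each consumed Q that goes to QD first rather than to Z (a selectivity, in the usual term), is k1 over k1 plus k2, 93.7%. Step 5 merely turns QD into DQD, so the share equals the fork share minus DQD per Q consumed, all as fractions of the Q charge.

With no DQD, the fork share is the ceiling. I tighten it for alder. If D merely kept pace with Q, the Q left after the run would be about 1.67%, less than the surplus of D over Q, 10.0% of the Q charge. Step 5 runs at 0.0363 times QD over Q against the consumption of Q, and summing that down to 10.0% of Q left lowers the ceiling to 88.4%. For the floor, each DQD costs one D, and the D free for it is at most the surplus plus the Q left, so if the Q left in alder is below 10.0%, the alder share stays above 71.5%.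

The forecast gives 74.7% for larch, 84.5% for alder, 77.6% for elm and 87.6% for cedar, and names cedar; of larch it says “early excess D is lost to J and to over-reaction”. Its alder figure lies inside my bracket.

The simulation gives 75.6% for larch, 84.5% for alder, 77.6% for elm and 87.8% for cedar, so cedar leads, as forecast. In alder, 2.3% of Q and 9.01% of DQD stand at the end, and the fork share minus DQD per Q consumed gives 84.5%. The neighbour is larch with 0.28 M of D, 2.80 equiv: it keeps 16% of Q and holds 26.2% as DQD, so the same subtraction gives 62.5%, and that flask's share stands at 62.6%.

The numbers of this flask come from no measurement; no experiment stands behind them.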